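## Analysis of the target

Artelasticin is a flavone with no stereocentre. Ring A (C4a to C8a) is a fully substituted phloroglucinol ring with hydroxyls at C5 and C7 and prenyl groups at C6 and C8. Ring C is the 4-pyranone and carries a third prenyl group at C3. Ring B is a 2',4'-dihydroxyphenyl group bonded through C1' to C2. All three side-chain double bonds end in a gem-dimethyl group, so no alkene geometry has to be set.

The sensitive features are the three prenyl groups, each next to a phenol (C6 between O5 and O7, C8 beside O7, the C3 prenyl within reach of O2'). Strong Brønsted or Lewis acids therefore close chroman-type rings. The electron-rich rings and the alkenes also exclude oxidants, hydrogenolysis and electrophilic halogen.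

The hard part is the C2/C3 edge of ring C: an ortho-oxygenated aryl group at C2 stands beside the C3 prenyl group. Classical ring closures force both into one congested 2-substituted 1,3-diketone. The hexasubstituted ring A is a second, lesser problem.

The strategy rests on ring B. Its two oxygens sit 1,3 to each other on the four-carbon stretch C2' to C5'. The remaining two carbons, C1' (bonded to C2) and C6' (bearing only hydrogen), carry no heteroatom. Ring B is therefore the sum of a 1,3-dioxygenated diene and an ethynyl group on C2.

## Retrosynthetic reasoning

**16 to 15.** The two O–CH2 acetal bonds at O5 and O7 are cut last in the forward sense, so target 16 goes back to its 5,7-bis(methoxymethyl) ether 15. Free ring A phenols would quench the silyl ketene acetal used one step earlier; as acetals they survive base, fluoride and heat. Ring B needs no protection of its own because it is formed with both oxygens silylated. The forward step must cleave two aryl acetals without letting a phenol add to a prenyl double bond.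

**15 to 9 and 12.** Ring B is cut at C1'–C2' and at C5'–C6'. This leaves C1' and C6' on the chromone as the ethynyl group of 9, and C2' to C5' with both oxygens as diene 12. Cutting here, and not at C2–C1' or within ring C, means the bulky ortho-oxygenated ring is never carried through the closure of ring C. Only a linear two-carbon unit stands beside the C3 prenyl group until the last carbon–carbon bonds form. The forward reaction must join the nucleophilic CH2 end of 12 to the terminal alkyne carbon of 9, close the ring at C1', and aromatize by loss of the methoxy group and the silyl groups.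

**9 to 8.** The terminal C–H is traced back to a C–Si bond. The silyl cap on 8 is needed earlier to block the alkyne terminus against conjugate addition and deprotonation.

**8 to 7.** Ring C is opened at O1–C2, with the C2=C3 double bond arising by dehydration. This gives 1,3-diketone 7, in which the free ortho phenol is poised to add to the alkynyl ketone carbonyl. This is the standard chromone disconnection and puts the C3 prenyl group on the central carbon of the diketone. The forward step must direct the phenol to the carbonyl carbon, not an enol oxygen to the alkyne.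

**7 to 5 and 6.** The C2–C3 bond is cut, giving the enolate of ketone 5 and the non-enolizable ester 6. Ester 6 brings in C2 and both alkyne carbons in one step.

**5 to 4 and 2.** The bond between C3 and its prenyl CH2 is cut, which is alkylation of the methyl ketone 4 with prenyl bromide 2. Installing this group before ring C exists avoids any later substitution at C3 of a chromone.

**4 to 3.** The two acetal O–C bonds are cut. In triol 3 the phenol para to the acetyl group and one ortho phenol are free to react, while the second ortho phenol is held in a hydrogen bond to the ketone. That phenol later becomes O1.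

**3 to 1 and 2.** The two aryl–CH2 bonds at the future C6 and C8 are cut. The only two free ring positions of 1 are the nucleophilic carbons of a phloroglucinol phenolate, so ring A is reached in one step from two commercial materials.

**12 to 11 to 10.** Two O–Si bonds are cut in turn. The diene is the doubly enol-silylated form of methyl acetoacetate 10, by way of the mono silyl enol ether 11.

## Alternatives that were turned down

**Alternative 1: benzannulation to build ring A.**
- Disconnection: ring A is taken apart at C8a–C8, C7–C6 and C8a–C4a into 3-ethoxy-2-prenylcyclobutenone A1 and the prenyl-substituted triisopropylsilyl ynol ether A2.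
- Forward key step: heating opens A1 to a vinylketene, which adds to A2 in a [2+2] sense. A second electrocyclic opening and a six-electron closure give phenol A3 with three differently substituted oxygens (a Danheiser-type benzannulation).
- For: every substituent of ring A is placed without ambiguity, and there is no statistical prenylation. On regiocontrol of ring A it is stronger than step 1 of the chosen route.
- Against: it rebuilds the part of the molecule that compound 3 supplies in one step. A1 and A2 each need several steps. The ketene intermediates carry a prenyl alkene close enough for intramolecular [2+2] addition. After A3, C4a still has to be acylated in the presence of acid-sensitive prenyl groups. The crowded C2/C3 edge is untouched. The ethyl ether at O5 would need a Lewis-acidic dealkylation at the end, which three prenyl groups beside phenols do not tolerate.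
- Comparison: the chosen strategy accepts a moderate first step and spends its new chemistry where the structural difficulty lies, in far fewer steps.

**Alternative 2: thermal union of a phloroglucinol with a beta-ketoester.**
- Disconnection: ring C is cut at C4–C4a and O1–C2 into 2,4-diprenylphloroglucinol A4 and the alpha-prenyl aroylacetate A5 carrying ring B as its bis(tert-butyldimethylsilyl) ether.
- Forward key step: the two are heated strongly without solvent (a Mentzer-type pyrone synthesis), giving the flavone A6, which needs only desilylation.
- For: it is the shortest and most convergent plan, and on step count it is stronger than the chosen route. A4 has a single free ring carbon flanked by two equivalent hydroxyls, so there is no regiochemical question.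
- Against: the temperature is far above what ortho-prenyl phenols and aryl silyl ethers tolerate (ring closure of phenol onto alkene, sigmatropic shifts, silyl migration). A5 is alpha-substituted and ortho-substituted, the least reactive kind of ketoester for this condensation. Coumarin formation competes. The closure of O1–C2 must still take place at a hindered ortho-oxygenated aryl ketone beside a prenyl group, so the crowding problem is faced at the hottest step.
- Comparison: the chosen strategy forms its bonds below about 100 °C and with a small alkyne at C2, at the cost of more steps.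

**Alternative 3: rhodium-catalysed aldehyde C–H annulation.**
- Disconnection: ring C is cut at C4–C3 and O1–C2 into the ring A salicylaldehyde A7 and the aryl prenyl alkyne A8.
- Forward key step: a pentamethylcyclopentadienyl rhodium catalyst in the trivalent state activates the aldehyde C–H bond under direction of the phenoxide. The alkyne inserts, C–O reductive elimination closes ring C, and a divalent copper carboxylate reoxidizes the metal. The product is the tetrakis(methoxymethyl) ether A9.
- For: the reaction class is established for salicylaldehydes and internal alkynes, so on precedent it is stronger than the chosen key step. It is convergent, and the usual insertion sense places the aryl group next to oxygen, as required.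
- Against: both partners lie at the unfavourable edge of the scope. The formyl group of A7 is flanked by a hydroxyl and an acetal oxygen, with a prenyl group beside the directing phenol. A8 has an ortho-alkoxy aryl group, which slows insertion and erodes its regioselectivity, and a 1,4-enyne that can isomerize. Three trisubstituted alkenes meet an oxidizing metal system capable of allylic activation. Decarbonylation competes. Four acetals must be cleaved at the end, which doubles the acid exposure of the phenol/prenyl pairs.
- Comparison: the chosen strategy uses no transition metal in the ring-forming step, keeps the substituent at C2 small while the bonds form, and ends with only two acetals to remove.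

Key step: step 9

Remark: 7 is written as the open 1,3-diketone although it will equilibrate with its enol and cyclic hemiketal forms. The double-bond geometry of 11 and of the ketene acetal end of 12 is left undefined because it is erased when ring B becomes aromatic.

## Route

Step 1
Reactants: 1 2,4,6-trihydroxyacetophenone; 2 prenyl bromide
Product: 3 1-[2,4,6-trihydroxy-3,5-bis(3-methylbut-2-enyl)phenyl]ethanone
Conditions: 2 (2.2 equiv), 10% aq KOH, 0 °C → rt
Reagents that add atoms: none
Why: C-alkylation of an acylphloroglucinol phenolate; in water the phenoxide oxygens are hydrogen-bonded, so the two free ring carbons react with the allylic bromide. The reaction is statistical, so a moderate yield is expected after separation from mono-prenylated and geminally over-alkylated material.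

Step 2
Reactants: 3 1-[2,4,6-trihydroxy-3,5-bis(3-methylbut-2-enyl)phenyl]ethanone
Product: 4 1-[2-hydroxy-4,6-bis(methoxymethoxy)-3,5-bis(3-methylbut-2-enyl)phenyl]ethanone
Conditions: MOMCl (2.2 equiv), i-Pr2NEt (3 equiv), CH2Cl2, 0 °C → rt
Reagents that add atoms: chloromethyl methyl ether, COCCl
Why: Williamson-type O-alkylation; the phenol para to the acetyl group and the ortho phenol not engaged in hydrogen bonding react, and the remaining ortho phenol is held by the carbonyl and stays free with two equivalents of reagent.

Step 3
Reactants: 4 1-[2-hydroxy-4,6-bis(methoxymethoxy)-3,5-bis(3-methylbut-2-enyl)phenyl]ethanone; 2 prenyl bromide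
Product: 5 1-[2-hydroxy-4,6-bis(methoxymethoxy)-3,5-bis(3-methylbut-2-enyl)phenyl]-5-methylhex-4-en-1-one
Conditions: LDA (2.3 equiv), THF, −78 °C; 2 (1.05 equiv), −78 → 0 °C; AcOH quench
Reagents that add atoms: none
Why: Enolate alkylation through the O,C-dianion; the methyl ketone enolate is far more nucleophilic than the chelated lithium phenoxide and displaces bromide at the primary allylic carbon, and one equivalent of halide at low temperature limits double alkylation.

Step 4
Reactants: 5 1-[2-hydroxy-4,6-bis(methoxymethoxy)-3,5-bis(3-methylbut-2-enyl)phenyl]-5-methylhex-4-en-1-one; 6 ethyl 3-(trimethylsilyl)propiolate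
Product: 7 1-[2-hydroxy-4,6-bis(methoxymethoxy)-3,5-bis(3-methylbut-2-enyl)phenyl]-2-(3-methylbut-2-enyl)-5-(trimethylsilyl)pent-4-yne-1,3-dione
Conditions: LiHMDS (3.2 equiv), THF, −78 °C; 6 (1.3 equiv), −78 → −20 °C; AcOH quench
Reagents that add atoms: none
Why: Crossed Claisen condensation of a ketone enolate with a non-enolizable ester; the silyl group shields the alkyne terminus from conjugate addition, and deprotonation of the product to the diketonate drives the acylation and protects the new ynone. The new stereocentre is racemic and is lost in the next step.

Step 5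
Reactants: 7 1-[2-hydroxy-4,6-bis(methoxymethoxy)-3,5-bis(3-methylbut-2-enyl)phenyl]-2-(3-methylbut-2-enyl)-5-(trimethylsilyl)pent-4-yne-1,3-dione
Product: 8 5,7-bis(methoxymethoxy)-3,6,8-tris(3-methylbut-2-enyl)-2-[(trimethylsilyl)ethynyl]chromen-4-one
Conditions: p-TsOH·H2O (10 mol %), 4 Å MS, CH2Cl2, rt
Reagents that add atoms: none
Why: Cyclodehydration of a 1-(2-hydroxyaryl)-1,3-dione to a chromone; the phenol adds to the electrophilic alkynyl ketone (6-exo-trig) and the hemiketal loses water through the enol of the aryl ketone. Catalytic acid in a dry aprotic solvent with sieves should spare the acetals and the prenyl groups.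

Step 6
Reactants: 8 5,7-bis(methoxymethoxy)-3,6,8-tris(3-methylbut-2-enyl)-2-[(trimethylsilyl)ethynyl]chromen-4-one
Product: 9 2-ethynyl-5,7-bis(methoxymethoxy)-3,6,8-tris(3-methylbut-2-enyl)chromen-4-one
Conditions: TBAF (1.1 equiv), AcOH (1.5 equiv), THF, −20 → 0 °C
Reagents that add atoms: none
Why: Fluoride-induced protodesilylation of an alkynylsilane; buffering with acetic acid keeps basic species from adding to the electron-poor terminal alkyne.

Step 7
Reactants: 10 methyl acetoacetate
Product: 11 methyl 3-(trimethylsilyloxy)but-2-enoate
Conditions: TMSCl, Et3N, hexane, rt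
Reagents that add atoms: chlorotrimethylsilane, C[Si](C)(C)Cl
Why: O-silylation of the ammonium enolate of a beta-ketoester gives the silyl enol ether; this is the standard first stage of the diene preparation.

Step 8
Reactants: 11 methyl 3-(trimethylsilyloxy)but-2-enoate
Product: 12 1-methoxy-1,3-bis(trimethylsilyloxy)buta-1,3-diene
Conditions: LDA (1.1 equiv), THF, −78 °C; TMSCl, −78 °C → rt; distillation
Reagents that add atoms: chlorotrimethylsilane, C[Si](C)(C)Cl
Why: Gamma-deprotonation gives the extended ester dienolate, which is silylated on oxygen to the silyl ketene acetal; the diene is moisture-sensitive and is used freshly distilled.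

Step 9
Reactants: 9 2-ethynyl-5,7-bis(methoxymethoxy)-3,6,8-tris(3-methylbut-2-enyl)chromen-4-one; 12 1-methoxy-1,3-bis(trimethylsilyloxy)buta-1,3-diene
Product: 15 2-(2,4-dihydroxyphenyl)-5,7-bis(methoxymethoxy)-3,6,8-tris(3-methylbut-2-enyl)chromen-4-one (artelasticin 5,7-bis(methoxymethyl) ether), via cyclohexadiene cycloadduct 13 (not isolated), via aryl bis(trimethylsilyl) ether 14 (not isolated)
Conditions: 12 (3 equiv), toluene, 80 °C, sealed tube; then PPTS (0.2 equiv), MeOH–THF, rt
Reagents that add atoms: none
Why: Proposed new method: the terminal alkyne carbon of 9 is the remote acceptor position of the vinylogous ynone O=C4–C3=C2–C≡CH, so the nucleophilic CH2 terminus of 12 bonds there to form C5'–C6', and the resulting allenyl dienolate closes through its central carbon onto the silyloxy(methoxy)carbenium carbon to form C1'–C2'; a concerted, asynchronous [4+2] addition gives the same two bonds. The closest known reaction type is the Diels–Alder addition and aromatization of 1-methoxy-1,3-bis(silyloxy)dienes with alkynyl ketones and alkynoates to give 2,4-dihydroxyaryl ketones and esters; new here is a dienophile whose activation is relayed through the chromone C2=C3 bond. Ring B closes either suprafacially in the [4+2] mode or, in the stepwise variant, by a 6-(enolendo)-exo-trig attack on the oxocarbenium carbon. Cycloadduct 13 has a mixed silyl methyl ketal at C2' and a CH2 group at C5'; ionization of the ketal and loss of the C5' proton expel methanol and give the aromatic bis(silyl) ether 14, and methanolysis under pyridinium tosylate frees both phenols without touching the methoxymethyl ethers. No stereocentre survives, because C2' becomes aromatic. The selectivity needed is regiochemical: the ketene acetal carbon must end on C1' so that the oxygens sit at C2' and C4'. This follows from the matched polarization of the two partners and is reinforced sterically, since the other electrophilic site, C2, is fully substituted and shielded by the C3 prenyl group. Only a linear two-carbon unit stands beside that prenyl group while the bonds form, which removes the crowding met when a preformed ortho-oxygenated aryl ketone is used.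

Step 10
Reactants: 15 2-(2,4-dihydroxyphenyl)-5,7-bis(methoxymethoxy)-3,6,8-tris(3-methylbut-2-enyl)chromen-4-one
Product: 16 artelasticin
Conditions: 3 M aq HCl, MeOH–THF, 40 °C
Reagents that add atoms: none
Why: Acid-catalysed acetal cleavage with methanol as trap for the methoxymethyl cation; the acetal peri to the carbonyl goes first and the hindered C7 acetal follows, and the low temperature and short contact time should keep the phenols from adding to the prenyl double bonds.

## Compound list

1 | 2,4,6-trihydroxyacetophenone | CC(=O)c1c(O)cc(O)cc1O | starting material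
2 | prenyl bromide (1-bromo-3-methylbut-2-ene) | CC(C)=CCBr | starting material
3 | 1-[2,4,6-trihydroxy-3,5-bis(3-methylbut-2-enyl)phenyl]ethanone | CC(=O)c1c(O)c(CC=C(C)C)c(O)c(CC=C(C)C)c1O | intermediate
4 | 1-[2-hydroxy-4,6-bis(methoxymethoxy)-3,5-bis(3-methylbut-2-enyl)phenyl]ethanone | CC(=O)c1c(O)c(CC=C(C)C)c(OCOC)c(CC=C(C)C)c1OCOC | intermediate
5 | 1-[2-hydroxy-4,6-bis(methoxymethoxy)-3,5-bis(3-methylbut-2-enyl)phenyl]-5-methylhex-4-en-1-one | CC(C)=CCCC(=O)c1c(O)c(CC=C(C)C)c(OCOC)c(CC=C(C)C)c1OCOC | intermediate
6 | ethyl 3-(trimethylsilyl)propiolate | CCOC(=O)C#C[Si](C)(C)C | starting material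
7 | 1-[2-hydroxy-4,6-bis(methoxymethoxy)-3,5-bis(3-methylbut-2-enyl)phenyl]-2-(3-methylbut-2-enyl)-5-(trimethylsilyl)pent-4-yne-1,3-dione (racemic at C2; equilibrates with enol and cyclic hemiketal forms) | C[Si](C)(C)C#CC(=O)C(CC=C(C)C)C(=O)c1c(O)c(CC=C(C)C)c(OCOC)c(CC=C(C)C)c1OCOC | intermediate
8 | 5,7-bis(methoxymethoxy)-3,6,8-tris(3-methylbut-2-enyl)-2-[(trimethylsilyl)ethynyl]chromen-4-one | C[Si](C)(C)C#Cc1oc2c(CC=C(C)C)c(OCOC)c(CC=C(C)C)c(OCOC)c2c(=O)c1CC=C(C)C | intermediate
9 | 2-ethynyl-5,7-bis(methoxymethoxy)-3,6,8-tris(3-methylbut-2-enyl)chromen-4-one | C#Cc1oc2c(CC=C(C)C)c(OCOC)c(CC=C(C)C)c(OCOC)c2c(=O)c1CC=C(C)C | intermediate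
10 | methyl acetoacetate | COC(=O)CC(C)=O | starting material
11 | methyl 3-(trimethylsilyloxy)but-2-enoate (E/Z mixture) | COC(=O)C=C(C)O[Si](C)(C)C | intermediate
12 | 1-methoxy-1,3-bis(trimethylsilyloxy)buta-1,3-diene | COC(O[Si](C)(C)C)=CC(=C)O[Si](C)(C)C | intermediate
13 | 2-[6-methoxy-4,6-bis(trimethylsilyloxy)cyclohexa-1,4-dien-1-yl]-5,7-bis(methoxymethoxy)-3,6,8-tris(3-methylbut-2-enyl)chromen-4-one (racemic; formed in the flask, not isolated) | COC1(O[Si](C)(C)C)C=C(O[Si](C)(C)C)CC=C1c1oc2c(CC=C(C)C)c(OCOC)c(CC=C(C)C)c(OCOC)c2c(=O)c1CC=C(C)C | intermediate
14 | 2-[2,4-bis(trimethylsilyloxy)phenyl]-5,7-bis(methoxymethoxy)-3,6,8-tris(3-methylbut-2-enyl)chromen-4-one (formed in the flask, not isolated) | C[Si](C)(C)Oc1ccc(-c2oc3c(CC=C(C)C)c(OCOC)c(CC=C(C)C)c(OCOC)c3c(=O)c2CC=C(C)C)c(O[Si](C)(C)C)c1 | intermediate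
15 | 2-(2,4-dihydroxyphenyl)-5,7-bis(methoxymethoxy)-3,6,8-tris(3-methylbut-2-enyl)chromen-4-one (artelasticin 5,7-bis(methoxymethyl) ether) | CC(C)=CCc1c(OCOC)c(CC=C(C)C)c2oc(-c3ccc(O)cc3O)c(CC=C(C)C)c(=O)c2c1OCOC | intermediate
16 | artelasticin | CC(C)=CCc1c(O)c(CC=C(C)C)c2oc(-c3ccc(O)cc3O)c(CC=C(C)C)c(=O)c2c1O | target

## Step count and risk

Total step count: 10. Longest linear sequence: 8 steps (steps 1 to 6, 9 and 10, from 1). The two-step diene branch (steps 7 and 8) joins at step 9.

**Step 9 (key step, proposed new method).**
- What may go wrong: the alkyne is activated only through the chromone double bond, so decomposition of the diene (hydrolysis, silyl transfer) may outrun addition. The sequence may also stall after the first carbon–carbon bond without ring closure. Portionwise addition of 12 or a mild Lewis acid such as ZnBr2 would be tried first.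
- Fallback by known chemistry, from 5, returning at 15: ring B is brought in preformed by the classical diketone route. The dilithio derivative of 5 (LiHMDS, THF, −78 °C) is acylated with 2,4-bis(tert-butyldimethylsilyloxy)benzoyl chloride; any O-aroylated material is carried on by Baker–Venkataraman rearrangement. This gives 1-[2,4-bis(tert-butyldimethylsilyloxy)phenyl]-3-[2-hydroxy-4,6-bis(methoxymethoxy)-3,5-bis(3-methylbut-2-enyl)phenyl]-2-(3-methylbut-2-enyl)propane-1,3-dione F1. Acid-catalysed cyclodehydration as in step 5 closes ring C to 2-[2,4-bis(tert-butyldimethylsilyloxy)phenyl]-5,7-bis(methoxymethoxy)-3,6,8-tris(3-methylbut-2-enyl)chromen-4-one F2. Buffered TBAF then removes the two silyl groups and gives 15.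

**Step 4.**
- What may go wrong: C-acylation of the hindered, tetrasubstituted enolate by an ester may be slow, so that proton transfer, conjugate addition to the ynoate or alkoxide-induced loss of the alkyne silyl group competes.
- Fallback, from 5, returning at 7: the same dianion is added to 3-(trimethylsilyl)propynal at −78 °C, a much faster aldol addition. This gives 3-hydroxy-1-[2-hydroxy-4,6-bis(methoxymethoxy)-3,5-bis(3-methylbut-2-enyl)phenyl]-2-(3-methylbut-2-enyl)-5-(trimethylsilyl)pent-4-yn-1-one F3 as a mixture of racemic diastereomers. Oxidation of the propargylic alcohol with activated MnO2 in CH2Cl2 gives 7.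

**Step 5.**
- What may go wrong: ring closure may be misdirected, with the diketone enol oxygen attacking the alkyne (6-endo-dig) to form a 4-pyranone. The acid may also cleave the acetal ortho to the ketone, or let the free phenol add to its neighbouring prenyl group.
- Fallback, from 5, returning at 8: the pyranone ring is closed before any alkyne is present.
  - Heating 5 with N,N-dimethylformamide dimethyl acetal gives the enaminone 3-(dimethylamino)-1-[2-hydroxy-4,6-bis(methoxymethoxy)-3,5-bis(3-methylbut-2-enyl)phenyl]-2-(3-methylbut-2-enyl)prop-2-en-1-one F4.
  - F4 cyclizes with loss of dimethylamine on mild acid treatment to 5,7-bis(methoxymethoxy)-3,6,8-tris(3-methylbut-2-enyl)chromen-4-one F5.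
  - Zincation at C2 with TMPZnCl·LiCl in THF (C3 is blocked, so C2 is the only ring C–H) and quenching with iodine give 2-iodo-5,7-bis(methoxymethoxy)-3,6,8-tris(3-methylbut-2-enyl)chromen-4-one F6.
  - Sonogashira coupling of F6 with ethynyltrimethylsilane (PdCl2(PPh3)2, CuI, Et3N) gives 8.

**Step 10.**
- What may go wrong: acid-induced addition of a free phenol to a neighbouring prenyl double bond (chroman formation at O7/C8, O5/C6 or O2'/C3 prenyl), or incomplete cleavage of the hindered acetal at C7.
- Fallback, from 15, returning at 16: the acetals are exchanged for silyl ethers under non-protic conditions and then hydrolysed at neutral pH. Treatment of 15 with excess TMSOTf and 2,2'-bipyridyl in MeCN at 0 °C converts the two aryl methoxymethyl ethers into trimethylsilyl ethers and silylates the ring B phenols. This gives 2-[2,4-bis(trimethylsilyloxy)phenyl]-3,6,8-tris(3-methylbut-2-enyl)-5,7-bis(trimethylsilyloxy)chromen-4-one F7. Addition of water then releases 16.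

## Further compounds

F1 | step 9 | 1-[2,4-bis(tert-butyldimethylsilyloxy)phenyl]-3-[2-hydroxy-4,6-bis(methoxymethoxy)-3,5-bis(3-methylbut-2-enyl)phenyl]-2-(3-methylbut-2-enyl)propane-1,3-dione | CC(C)=CCC(C(=O)c1ccc(O[Si](C)(C)C(C)(C)C)cc1O[Si](C)(C)C(C)(C)C)C(=O)c1c(O)c(CC=C(C)C)c(OCOC)c(CC=C(C)C)c1OCOC
F2 | step 9 | 2-[2,4-bis(tert-butyldimethylsilyloxy)phenyl]-5,7-bis(methoxymethoxy)-3,6,8-tris(3-methylbut-2-enyl)chromen-4-one | CC(C)=CCc1c(OCOC)c(CC=C(C)C)c2oc(-c3ccc(O[Si](C)(C)C(C)(C)C)cc3O[Si](C)(C)C(C)(C)C)c(CC=C(C)C)c(=O)c2c1OCOC
F3 | step 4 | 3-hydroxy-1-[2-hydroxy-4,6-bis(methoxymethoxy)-3,5-bis(3-methylbut-2-enyl)phenyl]-2-(3-methylbut-2-enyl)-5-(trimethylsilyl)pent-4-yn-1-one (mixture of racemic diastereomers) | C[Si](C)(C)C#CC(O)C(CC=C(C)C)C(=O)c1c(O)c(CC=C(C)C)c(OCOC)c(CC=C(C)C)c1OCOC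
F4 | step 5 | 3-(dimethylamino)-1-[2-hydroxy-4,6-bis(methoxymethoxy)-3,5-bis(3-methylbut-2-enyl)phenyl]-2-(3-methylbut-2-enyl)prop-2-en-1-one (enamine geometry not defined) | CN(C)C=C(CC=C(C)C)C(=O)c1c(O)c(CC=C(C)C)c(OCOC)c(CC=C(C)C)c1OCOC
F5 | step 5 | 5,7-bis(methoxymethoxy)-3,6,8-tris(3-methylbut-2-enyl)chromen-4-one | CC(C)=CCc1coc2c(CC=C(C)C)c(OCOC)c(CC=C(C)C)c(OCOC)c2c1=O
F6 | step 5 | 2-iodo-5,7-bis(methoxymethoxy)-3,6,8-tris(3-methylbut-2-enyl)chromen-4-one | CC(C)=CCc1c(I)oc2c(CC=C(C)C)c(OCOC)c(CC=C(C)C)c(OCOC)c2c1=O
F7 | step 10 | 2-[2,4-bis(trimethylsilyloxy)phenyl]-3,6,8-tris(3-methylbut-2-enyl)-5,7-bis(trimethylsilyloxy)chromen-4-one | CC(C)=CCc1c(O[Si](C)(C)C)c(CC=C(C)C)c2oc(-c3ccc(O[Si](C)(C)C)cc3O[Si](C)(C)C)c(CC=C(C)C)c(=O)c2c1O[Si](C)(C)C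
A1 | alternative 1 | 3-ethoxy-2-(3-methylbut-2-enyl)cyclobut-2-en-1-one | CCOC1=C(CC=C(C)C)C(=O)C1
A2 | alternative 1 | triisopropyl[(5-methylhex-4-en-1-yn-1-yl)oxy]silane | CC(C)=CCC#CO[Si](C(C)C)(C(C)C)C(C)C
A3 | alternative 1 | 5-ethoxy-2,4-bis(3-methylbut-2-enyl)-3-(triisopropylsilyloxy)phenol | Oc1cc(OCC)c(CC=C(C)C)c(O[Si](C(C)C)(C(C)C)C(C)C)c1CC=C(C)C
A4 | alternative 2 | 2,4-bis(3-methylbut-2-enyl)benzene-1,3,5-triol | Oc1cc(O)c(CC=C(C)C)c(O)c1CC=C(C)C
A5 | alternative 2 | ethyl 2-[2,4-bis(tert-butyldimethylsilyloxy)benzoyl]-5-methylhex-4-enoate (racemic) | CCOC(=O)C(CC=C(C)C)C(=O)c1ccc(O[Si](C)(C)C(C)(C)C)cc1O[Si](C)(C)C(C)(C)C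
A6 | alternative 2 | artelasticin 2',4'-bis(tert-butyldimethylsilyl) ether | CC(C)=CCc1c(O)c(CC=C(C)C)c2oc(-c3ccc(O[Si](C)(C)C(C)(C)C)cc3O[Si](C)(C)C(C)(C)C)c(CC=C(C)C)c(=O)c2c1O
A7 | alternative 3 | 2-hydroxy-4,6-bis(methoxymethoxy)-3,5-bis(3-methylbut-2-enyl)benzaldehyde | O=Cc1c(O)c(CC=C(C)C)c(OCOC)c(CC=C(C)C)c1OCOC
A8 | alternative 3 | 2,4-bis(methoxymethoxy)-1-(5-methylhex-4-en-1-yn-1-yl)benzene | COCOc1ccc(C#CCC=C(C)C)c(OCOC)c1
A9 | alternative 3 | artelasticin tetrakis(methoxymethyl) ether | CC(C)=CCc1c(OCOC)c(CC=C(C)C)c2oc(-c3ccc(OCOC)cc3OCOC)c(CC=C(C)C)c(=O)c2c1OCOC
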